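Compound numbers used throughout: ring B bromide **5**, ring A bromide **10**, vinylboronate **11**, conjunctive-coupling product **14**, alcohol **16**, target **20**.

## The problem

The target 20 is a (3R)-isoflavan: a chroman (ring A fused to ring C) whose C3 carries, through C1', a 2,2-dimethyl-2H-chromen-5-ol (ring B fused to the pyran ring D). Ring A bears 5-OMe and 7-OH; ring B bears 4'-OH and the 2'-oxygen that is tied up in ring D. The skeleton is two oxygenated arenes joined through the chain C2–C3–C4, so the carbon–carbon bonds to be made are C3–C1', C4–C4a and C2–C3, plus the ether bond O1–C2. C3 is the only stereocentre, a benzylic methine between two methylene groups; nothing in the molecule can relay to it, so a catalyst or reagent must set it, and afterwards it should never sit α to a carbonyl group. Five oxygens on two rings have different fates (O1, 5-OMe, 7-OH, 4'-OH, the ring D ether), and which becomes which is best decided by structure, not by late selective reactions. The cis-styrenyl double bond of ring D rules out hydrogenation and hydrogenolysis once it exists and limits strong acid and electrophilic oxidants; both arenes are electron-rich. The enabling feature is that C3–C4 is a two-carbon unit with ring B on C3 and ring A on C4, and that C4a lies between C5–O and C8a–O1. Ring A can therefore enter as an aryl electrophile with two equivalent ortho oxygens, a vinylboron unit can supply C3 and C4, ring B can migrate from boron to C3, and the boron left on C3 is the handle for C2.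

## Retrosynthesis

**20 back to 18.** The O–Si bonds at O7 and O4' are cut first (20 from bis-silyl ether 19), then the O–CH3 bond at O5 (19 from phenol 18). The methyl group is placed late because the ring A partner is only free of regiochemical questions while its two ortho oxygens are alike. The forward steps ask for a phenol methylation that spares aryl silyl ethers and a buffered fluoride desilylation.

**18 back to 16.** Ring C is opened at O1–C2, giving the phenol-diol 17 with a primary alcohol. The neighbouring cut O1–C8a would need an aryl C–O coupling and a halogen on ring A, whereas this cut uses a phenol that is already present. The two phenols of 17 are interchanged by rotation about C4–C4a, so closure onto either gives 18 and marks the survivor as the future 5-OMe. Triol 17 comes from the bis-acetal 16 by removal of two methoxymethyl groups; the forward reaction must spare the silyl ethers and ring D.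

**16 back to 14.** The C2–C3 bond is cut: C2 is a one-carbon carbenoid inserted into the C3–B bond of the secondary benzylic boronate 14, giving the primary boronate 15, which is oxidised to 16. Bringing C2 in on the alkene partner would put it on the wrong carbon or make C3 quaternary. The forward step must be stereoretentive, which a 1,2-boronate shift is.

**14 back to 5, 10 and 11.** Two bonds are cut at once, C3–C1' and C4–C4a, leading to the ate complex 13 and the ring A bromide 10; 13 comes from the chromenyllithium 12 and vinylboronate 11, and 12 from the ring B bromide 5. A stepwise union through a C3–C4 cut would need a stoichiometric auxiliary and an unstable trioxygenated benzyl halide. Cutting only C3–C1' would leave no handle for C2. Here three achiral pieces without stereocentres replace a chiral, fully protected diarylpropane. The forward reaction must set C3 by catalyst control, let the 1,2-shift outrun direct aryl–aryl coupling, and accept a doubly ortho-substituted bromide.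

**5 back to 1 and 3.** Ring D is cut at C3'–C(vinyl) and O–CMe2, giving the propargyl ether 4, made from the monosilylated bromophenol 2 and the propargylic chloride 3; 2 comes from 4-bromoresorcinol 1. The bromine serves twice: it blocks one ortho position so the rearrangement can only go between the two oxygens, and it later becomes the lithium of 12.

**10 back to 6.** The C–Br bond is cut to the aryllithium 9, obtained by deprotonation of 8 between its two acetal oxygens; 8 is the silyl ether of the bis-acetal 7, made from phloroglucinol 6. The mirror symmetry of 8 leaves a single doubly activated site, so no isomer question arises.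

## Roads not taken

**Alternative 1:** The cut lies in ring D (C3'–C(vinyl) and O–CMe2) and leads back to the 2'-O-(1,1-dimethylpropargyl) isoflavan A1. Heating A1 should give the bis-silyl ether A2 of the target by propargyl Claisen rearrangement to C3', hydrogen shift and oxa-6π closure.
- Merits: the fragile chromene appears last, so hydrogenation-based ways of setting C3 and benzyl-type protection stay open for the isoflavan core. The regiochemistry is clean because C1' blocks the other ortho position.
- Weak points: the cut does nothing for C3 or the C2–C3–C4 chain. An enantioselective isoflavan synthesis with three distinguishable phenols must come first. The 2'-OH to be propargylated is crowded by the C3 substituent. The whole advanced material is then heated to 150–180 °C.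
- Comparison: in protecting ring D from harsh reagents this road is better. The chosen plan runs the same cascade at step 3 on a simple bromophenol and must set against it that 5 survives t-BuLi, palladium, perborate and methanolic HCl. In return it solves the C3 problem in the same step that joins the fragments.

**Alternative 2:** The cuts are C3–C4 and O1–C2. The ring A ortho-hydroxybenzyl alcohol A3 releases the ortho-quinone methide A4, which combines with the enamine of the ring B arylacetaldehyde A5 under a chiral secondary amine catalyst. The product is lactol A6, with ring C closed and C3 set.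
- Merits: metal-free and convergent, and ring A arrives with 5-OMe in place, so no late methylation is needed. In convergence and step count after the union it is at least equal to the chosen plan.
- Weak points: A4 has no substituent on the methide carbon (C4 is CH2); such species are short-lived and oligomerise, and the enantioselective annulations of this type lean on substituted methides. C3 of A6 is α to a masked aldehyde that opens by ring–chain tautomerism and can epimerise through the enamine. Removing the C2 oxygen needs silane and Lewis acid beside MOM acetals and the chromene, or reduction to a diol and a second ring closure. A3 needs three differently treated oxygens on a phloroglucinol ring.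
- Comparison: the chosen plan sets against the shorter endgame a C–B stereocentre that cannot enolise and a symmetric ring A partner.

**Alternative 3:** Ring B itself is cut. Irradiation of the unsaturated diazo ketone A7, carried on a preformed (3R)-chroman, should give vinylketene A8 by Wolff rearrangement. A8 would combine with the prenyl siloxyalkyne A9 by [2+2] addition, 4π opening, 6π closure and tautomerisation to give phenol A10. The alkyne carbons become C3' (prenyl) and C4' (silyloxy), and the ketene carbonyl becomes the 2'-OH.
- Merits: the ring B substitution pattern is fixed by mechanism, and the 2'-OH arrives free and distinct from the 4'-oxygen. In this one respect it is better than the chosen plan; the prenyl phenol could then be cyclised oxidatively to ring D.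
- Weak points: C3 must already exist in A7, so a separate asymmetric synthesis of a chroman-3-yl building block is needed. The C3–H is adjacent to the carbene carbon, so a 1,2-hydrogen shift can compete with the Wolff rearrangement and erase the stereocentre. The route needs photochemistry and a sensitive ynol ether, builds an arene that can be bought as a resorcinol, and still needs an oxidative cyclisation on electron-rich rings.
- Comparison: the chosen plan answers the 2'/4' differentiation with the bromine of 1 and is shorter.

Key step: step 7

Assumption: the enantiomer of the MandyPhos ligand is the one that delivers the (R)-boronate 14; if induction with this pair of partners runs the other way, the mirror-image ligand is used and nothing else changes.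

## Route

Step 1
Reactants: 1 4-bromobenzene-1,3-diol (4-bromoresorcinol)
Product: 2 2-bromo-5-(triisopropylsilyloxy)phenol
Conditions: TIPSCl (1.0 equiv), imidazole, DMF, 0 °C
Reagents that add atoms: chlorotriisopropylsilane (TIPSCl), CC(C)[Si](Cl)(C(C)C)C(C)C
Why: Phenol silylation; the bulky silyl chloride should take the hydroxyl para to bromine because the other is shielded by the ortho bromine, and any bis-silyl ether or regioisomer is removed by chromatography.

Step 2
Reactants: 2 2-bromo-5-(triisopropylsilyloxy)phenol; 3 3-chloro-3-methylbut-1-yne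
Product: 4 [4-bromo-3-(2-methylbut-3-yn-2-yloxy)phenoxy]triisopropylsilane
Conditions: DBU, CuCl2·2H2O (1 mol%), MeCN, 0 °C
Reagents that add atoms: none
Why: Copper-catalysed O-propargylation of a phenol by a tertiary propargylic chloride through a copper acetylide-derived electrophile, the standard entry to aryl 1,1-dimethylpropargyl ethers, ortho-substituted phenols included; anhydrous conditions at 0 °C should keep the aryl silyl ether intact.

Step 3
Reactants: 4 [4-bromo-3-(2-methylbut-3-yn-2-yloxy)phenoxy]triisopropylsilane
Product: 5 8-bromo-2,2-dimethyl-5-(triisopropylsilyloxy)-2H-chromene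
Conditions: N,N-diethylaniline, 180 °C
Reagents that add atoms: none
Why: Aromatic propargyl Claisen rearrangement followed by enolisation, 1,5-hydrogen shift and oxa-6π electrocyclisation; bromine blocks one ortho position, so the [3,3] shift can only go to the carbon between the two oxygens, which fixes the 5-silyloxy-8-bromo pattern.

Step 4
Reactants: 6 benzene-1,3,5-triol (phloroglucinol)
Product: 7 3,5-bis(methoxymethoxy)phenol
Conditions: MOMCl (2.0 equiv), i-Pr2NEt, DMF, 0 °C to rt
Reagents that add atoms: chloromethyl methyl ether (MOMCl), COCCl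
Why: O-alkylation of phenols to MOM acetals; the reaction is statistical, the bis-ether is separated from mono- and tris-ethers by chromatography, and the cheap triol makes this acceptable at the first step of a fragment.

Step 5
Reactants: 7 3,5-bis(methoxymethoxy)phenol
Product: 8 [3,5-bis(methoxymethoxy)phenoxy]triisopropylsilane
Conditions: TIPSCl, imidazole, DMF, rt
Reagents that add atoms: chlorotriisopropylsilane (TIPSCl), CC(C)[Si](Cl)(C(C)C)C(C)C
Why: Silylation of the single free phenol; the silyl ether marks the future 7-OH and is orthogonal to the two acetals.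

Step 6
Reactants: 8 [3,5-bis(methoxymethoxy)phenoxy]triisopropylsilane
Product: 10 [4-bromo-3,5-bis(methoxymethoxy)phenoxy]triisopropylsilane, via aryllithium 9 (not isolated)
Conditions: n-BuLi, THF, 0 °C; then BrCH2CH2Br, −78 °C to rt
Reagents that add atoms: 1,2-dibromoethane, BrCCBr
Why: Directed ortho-metalation; the position between the two MOM ethers is doubly coordinated and the most acidic while the bulky silyl ether does not direct, and the aryllithium is brominated by halogen transfer from 1,2-dibromoethane with loss of ethene.

Step 7
Reactants: 5 8-bromo-2,2-dimethyl-5-(triisopropylsilyloxy)-2H-chromene; 11 4,4,5,5-tetramethyl-2-vinyl-1,3,2-dioxaborolane (vinylboronic acid pinacol ester); 10 [4-bromo-3,5-bis(methoxymethoxy)phenoxy]triisopropylsilane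
Product: 14 2-[(1R)-2-[2,6-bis(methoxymethoxy)-4-(triisopropylsilyloxy)phenyl]-1-[2,2-dimethyl-5-(triisopropylsilyloxy)-2H-chromen-8-yl]ethyl]-4,4,5,5-tetramethyl-1,3,2-dioxaborolane, via chromenyllithium 12 (not isolated), via lithium vinylboronate complex 13 (not isolated)
Conditions: t-BuLi (2.0 equiv), Et2O, −78 °C; 11, −78 to 0 °C; solvent changed to THF; 10, Pd(OAc)2 (3 mol%), MandyPhos (a 1,1'-bis(diarylphosphino)-2,2'-bis[α-(dimethylamino)benzyl]ferrocene, 3.6 mol%), KOTf (2 equiv), 60 °C
Reagents that add atoms: none
Why: Bromine–lithium exchange gives 12, which adds to boron of 11 to form the four-coordinate ate complex 13; zerovalent palladium carrying the chiral bisphosphine inserts into the C–Br bond of 10, potassium triflate removes bromide as insoluble KBr, and the resulting cationic aryl complex of divalent palladium binds the vinyl group of 13. Coordination makes the alkene electrophilic, so ring B shifts from boron to the α-carbon (C3–C1') anti to palladium while the β-carbon (C4) bonds to palladium, and reductive elimination then forms C4–C4a and returns zerovalent palladium. The closest known reaction type is the palladium/MandyPhos-catalysed enantioselective conjunctive cross-coupling of aryl(vinyl)boron ate complexes with aryl triflates or, with a triflate salt as halide scavenger, aryl bromides. No ring closes. The new stereocentre C3 is set by the ligand, which decides the face of the vinyl group that palladium occupies and hence the face to which ring B migrates; there is no substrate stereocentre to interfere. The step needs the metallate shift to outrun direct aryl transfer from boron to palladium and β-hydride elimination from the alkylpalladium intermediate; a chelating ligand on halide-free cationic palladium leaves one site, which the alkene takes, and the wide bite angle together with the crowded di-ortho-substituted aryl group should speed reductive elimination. Regiochemistry is not in question because 10 has a single C–Br bond flanked by two identical acetal oxygens, and the only other alkene, the hindered chromene double bond, is not activated by boron and should not compete for palladium.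

Step 8
Reactants: 14 2-[(1R)-2-[2,6-bis(methoxymethoxy)-4-(triisopropylsilyloxy)phenyl]-1-[2,2-dimethyl-5-(triisopropylsilyloxy)-2H-chromen-8-yl]ethyl]-4,4,5,5-tetramethyl-1,3,2-dioxaborolane
Product: 16 (2R)-3-[2,6-bis(methoxymethoxy)-4-(triisopropylsilyloxy)phenyl]-2-[2,2-dimethyl-5-(triisopropylsilyloxy)-2H-chromen-8-yl]propan-1-ol, via homologated boronate 15 (not isolated)
Conditions: BrCH2Cl, n-BuLi, THF, −78 °C to rt; then NaBO3·4H2O, THF/H2O, rt
Reagents that add atoms: bromochloromethane, ClCBr; sodium perborate tetrahydrate (NaBO3·4H2O), O.O.O.O.[Na+].[O-]OB=O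
Why: Matteson homologation; chloromethyllithium adds to boron and the C3 group migrates with retention, displacing chloride, and the new primary C–B bond is then oxidised with retention by perborate, which is mild enough for aryl silyl ethers. C3 is the migrating carbon and keeps its configuration.

Step 9
Reactants: 16 (2R)-3-[2,6-bis(methoxymethoxy)-4-(triisopropylsilyloxy)phenyl]-2-[2,2-dimethyl-5-(triisopropylsilyloxy)-2H-chromen-8-yl]propan-1-ol
Product: 17 2-[(2R)-2-[2,2-dimethyl-5-(triisopropylsilyloxy)-2H-chromen-8-yl]-3-hydroxypropyl]-5-(triisopropylsilyloxy)benzene-1,3-diol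
Conditions: HCl (1 M in MeOH), rt to 40 °C
Reagents that add atoms: none
Why: Acid-catalysed acetal exchange of the two aryl MOM ethers with methanol; aryl triisopropylsilyl ethers and 2,2-dimethylchromenes are expected to tolerate dilute methanolic HCl at this temperature.

Step 10
Reactants: 17 2-[(2R)-2-[2,2-dimethyl-5-(triisopropylsilyloxy)-2H-chromen-8-yl]-3-hydroxypropyl]-5-(triisopropylsilyloxy)benzene-1,3-diol
Product: 18 (3R)-3-[2,2-dimethyl-5-(triisopropylsilyloxy)-2H-chromen-8-yl]-7-(triisopropylsilyloxy)chroman-5-ol
Conditions: PPh3, DIAD, THF (0.02 M), 0 °C to rt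
Reagents that add atoms: none
Why: Intramolecular Mitsunobu etherification; the primary alcohol is activated as its oxyphosphonium salt and displaced by an ortho phenol in a 6-exo-tet closure. The two phenols are interchanged by rotation about C4–C4a, so either gives the same chroman, and C3 is not touched.

Step 11
Reactants: 18 (3R)-3-[2,2-dimethyl-5-(triisopropylsilyloxy)-2H-chromen-8-yl]-7-(triisopropylsilyloxy)chroman-5-ol
Product: 19 (3R)-3-[2,2-dimethyl-5-(triisopropylsilyloxy)-2H-chromen-8-yl]-5-methoxy-7-(triisopropylsilyloxy)chroman
Conditions: MeI, K2CO3, acetone, rt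
Reagents that add atoms: iodomethane, CI
Why: Williamson methylation of the only free phenol (5-OH); anhydrous carbonate in acetone at room temperature is mild enough for aryl triisopropylsilyl ethers.

Step 12
Reactants: 19 (3R)-3-[2,2-dimethyl-5-(triisopropylsilyloxy)-2H-chromen-8-yl]-5-methoxy-7-(triisopropylsilyloxy)chroman
Product: 20 (3R)-3-(5-hydroxy-2,2-dimethyl-2H-chromen-8-yl)-5-methoxychroman-7-ol
Conditions: TBAF, AcOH, THF, 0 °C to rt
Reagents that add atoms: none
Why: Fluoride cleavage of both aryl silyl ethers; acetic acid buffers the phenoxides so that the electron-rich bis-phenol and ring D are not exposed to strong base.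

## Compound list

1 | 4-bromobenzene-1,3-diol (4-bromoresorcinol) | Oc1ccc(Br)c(O)c1 | starting material
2 | 2-bromo-5-(triisopropylsilyloxy)phenol | Oc1cc(O[Si](C(C)C)(C(C)C)C(C)C)ccc1Br | intermediate
3 | 3-chloro-3-methylbut-1-yne | CC(C)(Cl)C#C | starting material
4 | [4-bromo-3-(2-methylbut-3-yn-2-yloxy)phenoxy]triisopropylsilane | C#CC(C)(C)Oc1cc(O[Si](C(C)C)(C(C)C)C(C)C)ccc1Br | intermediate
5 | 8-bromo-2,2-dimethyl-5-(triisopropylsilyloxy)-2H-chromene | Brc1ccc(O[Si](C(C)C)(C(C)C)C(C)C)c2c1OC(C)(C)C=C2 | intermediate
6 | benzene-1,3,5-triol (phloroglucinol) | Oc1cc(O)cc(O)c1 | starting material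
7 | 3,5-bis(methoxymethoxy)phenol | COCOc1cc(O)cc(OCOC)c1 | intermediate
8 | [3,5-bis(methoxymethoxy)phenoxy]triisopropylsilane | COCOc1cc(O[Si](C(C)C)(C(C)C)C(C)C)cc(OCOC)c1 | intermediate
9 | [2,6-bis(methoxymethoxy)-4-(triisopropylsilyloxy)phenyl]lithium | COCOc1cc(O[Si](C(C)C)(C(C)C)C(C)C)cc(OCOC)c1[Li] | intermediate
10 | [4-bromo-3,5-bis(methoxymethoxy)phenoxy]triisopropylsilane (2-bromo-1,3-bis(methoxymethoxy)-5-(triisopropylsilyloxy)benzene) | COCOc1cc(O[Si](C(C)C)(C(C)C)C(C)C)cc(OCOC)c1Br | intermediate
11 | 4,4,5,5-tetramethyl-2-vinyl-1,3,2-dioxaborolane | C=CB1OC(C)(C)C(C)(C)O1 | starting material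
12 | [2,2-dimethyl-5-(triisopropylsilyloxy)-2H-chromen-8-yl]lithium | [Li]c1ccc(O[Si](C(C)C)(C(C)C)C(C)C)c2c1OC(C)(C)C=C2 | intermediate
13 | lithium [2,2-dimethyl-5-(triisopropylsilyloxy)-2H-chromen-8-yl](vinyl)(pinacolato)borate | [Li+].C=C[B-]1(c2ccc(O[Si](C(C)C)(C(C)C)C(C)C)c3c2OC(C)(C)C=C3)OC(C)(C)C(C)(C)O1 | intermediate
14 | 2-[(1R)-2-[2,6-bis(methoxymethoxy)-4-(triisopropylsilyloxy)phenyl]-1-[2,2-dimethyl-5-(triisopropylsilyloxy)-2H-chromen-8-yl]ethyl]-4,4,5,5-tetramethyl-1,3,2-dioxaborolane | COCOc1cc(O[Si](C(C)C)(C(C)C)C(C)C)cc(OCOC)c1C[C@H](c1ccc(O[Si](C(C)C)(C(C)C)C(C)C)c2c1OC(C)(C)C=C2)B1OC(C)(C)C(C)(C)O1 | intermediate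
15 | 2-[(2R)-3-[2,6-bis(methoxymethoxy)-4-(triisopropylsilyloxy)phenyl]-2-[2,2-dimethyl-5-(triisopropylsilyloxy)-2H-chromen-8-yl]propyl]-4,4,5,5-tetramethyl-1,3,2-dioxaborolane | COCOc1cc(O[Si](C(C)C)(C(C)C)C(C)C)cc(OCOC)c1C[C@H](c1ccc(O[Si](C(C)C)(C(C)C)C(C)C)c2c1OC(C)(C)C=C2)CB1OC(C)(C)C(C)(C)O1 | intermediate
16 | (2R)-3-[2,6-bis(methoxymethoxy)-4-(triisopropylsilyloxy)phenyl]-2-[2,2-dimethyl-5-(triisopropylsilyloxy)-2H-chromen-8-yl]propan-1-ol | COCOc1cc(O[Si](C(C)C)(C(C)C)C(C)C)cc(OCOC)c1C[C@H](c1ccc(O[Si](C(C)C)(C(C)C)C(C)C)c2c1OC(C)(C)C=C2)CO | intermediate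
17 | 2-[(2R)-2-[2,2-dimethyl-5-(triisopropylsilyloxy)-2H-chromen-8-yl]-3-hydroxypropyl]-5-(triisopropylsilyloxy)benzene-1,3-diol | Oc1cc(O[Si](C(C)C)(C(C)C)C(C)C)cc(O)c1C[C@H](c1ccc(O[Si](C(C)C)(C(C)C)C(C)C)c2c1OC(C)(C)C=C2)CO | intermediate
18 | (3R)-3-[2,2-dimethyl-5-(triisopropylsilyloxy)-2H-chromen-8-yl]-7-(triisopropylsilyloxy)chroman-5-ol | Oc1cc(O[Si](C(C)C)(C(C)C)C(C)C)cc2c1C[C@H](c1ccc(O[Si](C(C)C)(C(C)C)C(C)C)c3c1OC(C)(C)C=C3)CO2 | intermediate
19 | (3R)-3-[2,2-dimethyl-5-(triisopropylsilyloxy)-2H-chromen-8-yl]-5-methoxy-7-(triisopropylsilyloxy)chroman | COc1cc(O[Si](C(C)C)(C(C)C)C(C)C)cc2c1C[C@H](c1ccc(O[Si](C(C)C)(C(C)C)C(C)C)c3c1OC(C)(C)C=C3)CO2 | intermediate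
20 | (3R)-3-(5-hydroxy-2,2-dimethyl-2H-chromen-8-yl)-5-methoxychroman-7-ol | COc1cc(O)cc2c1C[C@H](c1ccc(O)c3c1OC(C)(C)C=C3)CO2 | target

## Step count and risk

Total steps: 12. Longest linear sequence: 9 steps (steps 1–3 or steps 4–6, then steps 7–12).

**Step 7 (key step).** Oxidative addition and alkene binding may be slow at the doubly ortho-substituted, electron-rich bromide. Residual bromide could then hold the catalyst, and direct aryl transfer to palladium or β-hydride elimination could overtake the metallate shift. Facial discrimination could also be lower than with unhindered electrophiles.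

Fallback (sets out from 5 and from aryllithium 9, returns at 16): the union is made by an auxiliary-controlled C3–C4 alkylation (Evans alkylation), bypassing steps 7 and 8.
- Ring B side: coupling of 5 with the Reformatsky reagent BrZnCH2CO2Et (Pd2(dba)3, XPhos, THF) should give ethyl 2-[2,2-dimethyl-5-(triisopropylsilyloxy)-2H-chromen-8-yl]acetate F1. Saponification (LiOH, aqueous THF, 0 °C) gives 2-[2,2-dimethyl-5-(triisopropylsilyloxy)-2H-chromen-8-yl]acetic acid F2. Activation as the pivalic mixed anhydride and acylation of lithiated (R)-4-benzyloxazolidin-2-one gives (4R)-4-benzyl-3-{2-[2,2-dimethyl-5-(triisopropylsilyloxy)-2H-chromen-8-yl]acetyl}oxazolidin-2-one F3.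
- Ring A side: 9 is quenched with paraformaldehyde to give [2,6-bis(methoxymethoxy)-4-(triisopropylsilyloxy)phenyl]methanol F4. PPh3/CBr4 (CH2Cl2, 0 °C) converts it into [4-(bromomethyl)-3,5-bis(methoxymethoxy)phenoxy]triisopropylsilane F5, which is used at once.
- Union: the sodium enolate of F3 (NaN(SiMe3)2, THF, −78 °C) is alkylated by F5 on the face away from the benzyl group of the auxiliary, giving (4R)-4-benzyl-3-{(2R)-3-[2,6-bis(methoxymethoxy)-4-(triisopropylsilyloxy)phenyl]-2-[2,2-dimethyl-5-(triisopropylsilyloxy)-2H-chromen-8-yl]propanoyl}oxazolidin-2-one F6. LiBH4 then releases 16 and the auxiliary, and the route resumes at step 9.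

**Step 8.** The ate complex may form incompletely at the hindered secondary benzylic boron, and the thermally fragile chloromethyllithium may decay before capture. Unchanged 14 would then be oxidised to the secondary carbinol.

Fallback (sets out from 14, returns at 15): preformed dichloromethyllithium (CH2Cl2, n-BuLi, THF, −100 °C, then ZnCl2 on warming) is a more persistent carbenoid. It should give 2-[(2R)-1-chloro-3-[2,6-bis(methoxymethoxy)-4-(triisopropylsilyloxy)phenyl]-2-[2,2-dimethyl-5-(triisopropylsilyloxy)-2H-chromen-8-yl]propyl]-4,4,5,5-tetramethyl-1,3,2-dioxaborolane F7 as both epimers at the chlorinated carbon. LiBHEt3 (THF, −78 °C to rt) adds hydride to boron and shifts it to carbon with loss of chloride, giving 15, which is oxidised as in step 8.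

**Step 9.** The acid may hydrate or oligomerise the ring D double bond, the aryl silyl ethers may partly be lost, or the second acetal may be removed incompletely.

Fallback (sets out from 16, returns at 17): the acetals are exchanged for labile silyl groups under non-acidic conditions. TMSOTf with 2,2'-bipyridyl (MeCN, 0 °C) should convert both aryl MOM ethers into trimethylsilyl ethers and silylate the alcohol, giving [(2R)-3-[2,6-bis(trimethylsilyloxy)-4-(triisopropylsilyloxy)phenyl]-2-[2,2-dimethyl-5-(triisopropylsilyloxy)-2H-chromen-8-yl]propoxy]trimethylsilane F8. Aqueous methanol then hydrolyses the three trimethylsilyl ethers to 17 while the triisopropylsilyl ethers stay.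

**Step 11.** Carbonate may remove an aryl silyl group, and the freed phenoxide would then be methylated at the wrong oxygen.

Fallback (sets out from 18, returns at 19): the phenol is methylated under neutral redox-condensation conditions (Mitsunobu methylation: MeOH, PPh3, DIAD, THF), so no phenoxide is generated; no new compound is made.

## Further compounds

F1 | step 7 | ethyl 2-[2,2-dimethyl-5-(triisopropylsilyloxy)-2H-chromen-8-yl]acetate | CCOC(=O)Cc1ccc(O[Si](C(C)C)(C(C)C)C(C)C)c2c1OC(C)(C)C=C2
F2 | step 7 | 2-[2,2-dimethyl-5-(triisopropylsilyloxy)-2H-chromen-8-yl]acetic acid | OC(=O)Cc1ccc(O[Si](C(C)C)(C(C)C)C(C)C)c2c1OC(C)(C)C=C2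
F3 | step 7 | (4R)-4-benzyl-3-{2-[2,2-dimethyl-5-(triisopropylsilyloxy)-2H-chromen-8-yl]acetyl}oxazolidin-2-one | O=C1OC[C@@H](Cc2ccccc2)N1C(=O)Cc3ccc(O[Si](C(C)C)(C(C)C)C(C)C)c4c3OC(C)(C)C=C4
F4 | step 7 | [2,6-bis(methoxymethoxy)-4-(triisopropylsilyloxy)phenyl]methanol | COCOc1cc(O[Si](C(C)C)(C(C)C)C(C)C)cc(OCOC)c1CO
F5 | step 7 | [4-(bromomethyl)-3,5-bis(methoxymethoxy)phenoxy]triisopropylsilane | COCOc1cc(O[Si](C(C)C)(C(C)C)C(C)C)cc(OCOC)c1CBr
F6 | step 7 | (4R)-4-benzyl-3-{(2R)-3-[2,6-bis(methoxymethoxy)-4-(triisopropylsilyloxy)phenyl]-2-[2,2-dimethyl-5-(triisopropylsilyloxy)-2H-chromen-8-yl]propanoyl}oxazolidin-2-one | O=C1OC[C@@H](Cc2ccccc2)N1C(=O)[C@H](Cc3c(OCOC)cc(O[Si](C(C)C)(C(C)C)C(C)C)cc3OCOC)c4ccc(O[Si](C(C)C)(C(C)C)C(C)C)c5c4OC(C)(C)C=C5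
F7 | step 8 | 2-[(2R)-1-chloro-3-[2,6-bis(methoxymethoxy)-4-(triisopropylsilyloxy)phenyl]-2-[2,2-dimethyl-5-(triisopropylsilyloxy)-2H-chromen-8-yl]propyl]-4,4,5,5-tetramethyl-1,3,2-dioxaborolane (both epimers at C1) | COCOc1cc(O[Si](C(C)C)(C(C)C)C(C)C)cc(OCOC)c1C[C@H](c1ccc(O[Si](C(C)C)(C(C)C)C(C)C)c2c1OC(C)(C)C=C2)C(Cl)B1OC(C)(C)C(C)(C)O1
F8 | step 9 | [(2R)-3-[2,6-bis(trimethylsilyloxy)-4-(triisopropylsilyloxy)phenyl]-2-[2,2-dimethyl-5-(triisopropylsilyloxy)-2H-chromen-8-yl]propoxy]trimethylsilane | C[Si](C)(C)Oc1cc(O[Si](C(C)C)(C(C)C)C(C)C)cc(O[Si](C)(C)C)c1C[C@H](c1ccc(O[Si](C(C)C)(C(C)C)C(C)C)c2c1OC(C)(C)C=C2)CO[Si](C)(C)C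
F0 | step 11 | none | none
A1 | alternative 1 | (3R)-7-(tert-butyldimethylsilyloxy)-3-[4-(tert-butyldimethylsilyloxy)-2-(2-methylbut-3-yn-2-yloxy)phenyl]-5-methoxychroman | COc1cc(O[Si](C)(C)C(C)(C)C)cc2c1C[C@H](c1ccc(O[Si](C)(C)C(C)(C)C)cc1OC(C)(C)C#C)CO2
A2 | alternative 1 | (3R)-7-(tert-butyldimethylsilyloxy)-3-[5-(tert-butyldimethylsilyloxy)-2,2-dimethyl-2H-chromen-8-yl]-5-methoxychroman | COc1cc(O[Si](C)(C)C(C)(C)C)cc2c1C[C@H](c1ccc(O[Si](C)(C)C(C)(C)C)c3c1OC(C)(C)C=C3)CO2
A3 | alternative 2 | 2-(hydroxymethyl)-3-methoxy-5-(methoxymethoxy)phenol | COCOc1cc(O)c(CO)c(OC)c1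
A4 | alternative 2 | 5-methoxy-3-(methoxymethoxy)-6-methylidenecyclohexa-2,4-dien-1-one | C=C1C(=O)C=C(OCOC)C=C1OC
A5 | alternative 2 | 2-[2,2-dimethyl-5-(methoxymethoxy)-2H-chromen-8-yl]acetaldehyde | COCOc1ccc(CC=O)c2c1C=CC(C)(C)O2
A6 | alternative 2 | (3R)-3-[2,2-dimethyl-5-(methoxymethoxy)-2H-chromen-8-yl]-5-methoxy-7-(methoxymethoxy)chroman-2-ol (both anomers) | COc1cc(OCOC)cc2c1C[C@H](c1ccc(OCOC)c3c1OC(C)(C)C=C3)C(O)O2
A7 | alternative 3 | 4-diazo-4-[(3R)-5-methoxy-7-(triisopropylsilyloxy)chroman-3-yl]but-1-en-3-one | COc1cc(O[Si](C(C)C)(C(C)C)C(C)C)cc2c1C[C@H](C(=[N+]=[N-])C(=O)C=C)CO2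
A8 | alternative 3 | 2-[(3R)-5-methoxy-7-(triisopropylsilyloxy)chroman-3-yl]buta-1,3-dien-1-one | COc1cc(O[Si](C(C)C)(C(C)C)C(C)C)cc2c1C[C@H](C(=C=O)C=C)CO2
A9 | alternative 3 | triisopropyl[(5-methylhex-4-en-1-yn-1-yl)oxy]silane | CC(C)=CCC#CO[Si](C(C)C)(C(C)C)C(C)C
A10 | alternative 3 | 6-[(3R)-5-methoxy-7-(triisopropylsilyloxy)chroman-3-yl]-2-(3-methylbut-2-enyl)-3-(triisopropylsilyloxy)phenol | COc1cc(O[Si](C(C)C)(C(C)C)C(C)C)cc2c1C[C@H](c1ccc(O[Si](C(C)C)(C(C)C)C(C)C)c(CC=C(C)C)c1O)CO2
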